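34% of target against 27%, both after 1.25 d: this pair, from the alpha run and the zeta flask, carries the argument.

| flask | substrate | salt in the second phase | spent carrier | remark | volume of the second phase over the first |
|---|---|---|---|---|---|
| zeta | 0.020 M | 1 equiv | 2.5 mol% | the very flask that is asked about, followed so far |  |
| alpha | 0.020 M | 1.5 equiv | 2.5 mol% | run made earlier |  |
| flask | 0.020 M | 1.00 equiv | 2.5 mol% |  | 1.0 |

| run | time / d | target / % | substrate / % |
|---|---|---|---|
| zeta | 0.417 | 8 | 95 |
| zeta | 1.25 | 27 | 76 |
| zeta | 2.00 | 38 | 62 |
| zeta | 3.00 | 45 | 53 |
| zeta | 5.00 | 61 | 37 |
| zeta | 6.00 | 64 | 34 |
| zeta | 8.00 | 71 | 28 |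
| alpha | 1.25 | 34 | 66 |
| alpha | 4.00 | 71 | 30 |
| alpha | 8.00 | 81 | 12 |
| alpha | 10.0 | 88 | 10 |
| alpha | 15.0 | 92 | 7 |
| alpha | 20.0 | 94 | 6 |
| alpha | 25.0 | 91 | 6 |

(standard deviation of a reading: 2 percentage points)

- factor on the rate of making target when 20% of the substrate are converted if salt in the second phase is charged twice over
- factor on the rate when 20% of the substrate are converted if spent carrier is charged at 12 mol% instead

- in the second phase: salt in the second phase, spent salt in the second phase; everything else is in the first
- charges count per volume of the first phase; a concentration in a rate is the amount of a species over the volume of its own phase; every rate counts per litre of the first phase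
- steps thought possible: spent carrier + salt in the second phase <-> fresh carrier + spent salt in the second phase; substrate + fresh carrier <-> target + spent carrier
- the earlier runs hold the two phases in the same ratio of volumes as the flask asked about
- no earlier run changes the charge of spent carrier; that part of a forecast is a guess

What does the extra salt buy? By that time the alpha run had made 1.26 times the target of the zeta flask on 1.50 times the salt. Call the logarithm of the factor on the rate over the logarithm of the factor on salt the salt order, n; taking the target made by equal time as the mean rate, these two readings give 0.569.

Is the step in which spent carrier takes up salt then the rate-limiting step? I would not call it that, since n reads below one.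

What happens on doubling? At 20% conversion the zeta flask and its doubled twin hold the same substrate, while salt stands at 2.25 times as much, so I reckon a factor of 1.59.

Isn't a comparison at equal time unfair? Yes. The alpha run had 66% substrate left against 76% in the zeta flask, so it worked on less, and each reading scatters by 2 percentage points. So I take n as reading low, with that scatter on top, and still commit to about 1.59.

And the carrier? No earlier run changes it, so proportion, 4.80, is my guess.

The forecast says 2.2 for doubled salt and 4.7 for the larger carrier charge, holding that "Salt-first-order behaviour suggests that carrier regeneration is limiting"; my salt factor is lower than its figure.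

The simulation gives 1.69 for doubled salt and 4.59 for the larger carrier charge.

    spent carrier + salt in the second phase ⇌ fresh carrier + spent salt in the second phase (K = 10.0, k = 0.00780 M⁻¹ s⁻¹)
    substrate + fresh carrier ⇌ target + spent carrier (K = 2.80, k = 0.0190 M⁻¹ s⁻¹)

In the zeta flask fresh carrier holds 38.8% of the catalyst charged at 2.50 d, and at 2.51 d it is made 1.01 times as fast as it is used, each step taken net. Put back through the salt order, the factor 1.69 on 2.25 times the salt comes to 0.646, beside the 0.569 that carries the scatter of its two readings. The same measure on spent carrier, from 4.59 at 12 mol%, comes to 0.972.

The data were generated by integration from invented constants; noise was put on by code.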